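**Plan**

- Retrosynthesis: the three acid-labile groups (tert-butyl ester, MOM ether, ring B methyl ether) are removed last. Ring B is then cut at C5'–C6' and C3'–C4' into a 2-pyrone and 1,1-dimethoxyethene, the pyrone C4–O(ring A) bond is cut next, and the pyrone is opened to a malonate and acetylketene.
- Feature used: ring B (C1' ether O, C2' H, C3' CH3, C4' H, C5' OH, C6' CO2H) is a 6-aryloxy-4-methylsalicylic acid. C6', C1', C2' and C3' are C3, C4, C5 and C6 of a 3-carboxy-4-aryloxy-6-methyl-2-pyrone, and C4'–C5'(O) is the ketene acetal.
- Forward: ring A is made as a fully substituted salicylate phenol from 2-chlororesorcinol (steps 1–7). The hydroxypyrone ring closes by lactonisation and is tosylated (steps 8–9), and the two halves are joined by addition–elimination at pyrone C4 (step 10). Ring B closes by cycloaddition with loss of CO2 and methanol (step 11), and BCl3 unmasks the target (step 12).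
- Stereochemistry: the target has no stereocentre. The bridged lactone formed in the key step is racemic and both of its centres vanish on aromatisation.

Key step: step 11

Remark on the chemistry: tert-butyl methyl malonate is chosen as the malonate so that the lactone closes on the methyl ester and the tert-butyl ester remains at pyrone C3.

**Route**

Step 1
Reactants: 1 2-chlorobenzene-1,3-diol (2-chlororesorcinol)
Product: 2 3-chloro-2,4-dihydroxybenzaldehyde
Conditions: POCl3, DMF, MeCN, 0 °C → rt; then H2O, 50 °C
Reagents that add atoms: N,N-dimethylformamide, CN(C)C=O (formyl carbon); water, O (carbonyl oxygen on hydrolysis)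
Why: Vilsmeier–Haack formylation; the chloroiminium electrophile can only enter the two equivalent positions ortho to one hydroxyl and para to the other, and hydrolysis of the iminium salt should give the aldehyde.

Step 2
Reactants: 2 3-chloro-2,4-dihydroxybenzaldehyde
Product: 3 3-chloro-2-hydroxy-4-(methoxymethoxy)benzaldehyde
Conditions: MOMCl (1.05 equiv), K2CO3, acetone, 0 °C → rt
Reagents that add atoms: chloromethyl methyl ether, COCCl
Why: Williamson-type O-alkylation; the hydroxyl para to the formyl group is the more acidic and is not held in the hydrogen bond to the carbonyl, so one equivalent of MOMCl with a weak base should take it alone.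

Step 3
Reactants: 3 3-chloro-2-hydroxy-4-(methoxymethoxy)benzaldehyde
Product: 4 3-chloro-2-methoxy-4-(methoxymethoxy)benzaldehyde
Conditions: MeI, K2CO3, DMF, 40 °C
Reagents that add atoms: iodomethane, CI
Why: Williamson O-methylation of the remaining, chelated phenol, which alkylates cleanly once the other hydroxyl is capped.

Step 4
Reactants: 4 3-chloro-2-methoxy-4-(methoxymethoxy)benzaldehyde
Product: 6 3-chloro-2-methoxy-4-(methoxymethoxy)phenol, via aryl formate 5 (not isolated)
Conditions: mCPBA, CH2Cl2, 0 °C → rt; then cat. K2CO3, MeOH, rt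
Reagents that add atoms: 3-chloroperoxybenzoic acid, OOC(=O)c1cccc(Cl)c1
Why: Dakin-type Baeyer–Villiger oxidation; the electron-rich aryl group (ortho methoxy, para alkoxy) migrates in the Criegee adduct to give the aryl formate, which mild methanolysis should cleave without touching the MOM acetal.

Step 5
Reactants: 6 3-chloro-2-methoxy-4-(methoxymethoxy)phenol
Product: 8 4-chloro-2-hydroxy-3-methoxy-5-(methoxymethoxy)benzaldehyde, via salicyl alcohol 7 (not isolated)
Conditions: MgCl2, Et3N, (CH2O)n, MeCN, reflux; aq. NH4Cl work-up
Reagents that add atoms: paraformaldehyde (as formaldehyde), C=O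
Why: Casnati–Skattebøl ortho-formylation; the magnesium phenoxide delivers formaldehyde to the only free ortho position, and the benzylic alkoxide so formed is oxidised by a second formaldehyde through hydride transfer.

Step 6
Reactants: 8 4-chloro-2-hydroxy-3-methoxy-5-(methoxymethoxy)benzaldehyde
Product: 9 4-chloro-2-hydroxy-3-methoxy-5-(methoxymethoxy)benzoic acid
Conditions: NaClO2, NaH2PO4, 2-methyl-2-butene, t-BuOH/H2O, rt
Reagents that add atoms: NaClO2 (sodium chlorite), [Na+].[O-]Cl=O
Why: Pinnick (Lindgren) oxidation; chlorous acid converts the aldehyde to the acid, and 2-methyl-2-butene traps the HOCl before it can chlorinate or oxidise the electron-rich ring.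

Step 7
Reactants: 9 4-chloro-2-hydroxy-3-methoxy-5-(methoxymethoxy)benzoic acid
Product: 10 methyl 4-chloro-2-hydroxy-3-methoxy-5-(methoxymethoxy)benzoate
Conditions: MeI, KHCO3, DMF, rt
Reagents that add atoms: iodomethane, CI
Why: SN2 esterification of the carboxylate; KHCO3 ionises only the carboxylic acid, so the phenol, hydrogen-bonded to the carbonyl, should stay free.

Step 8
Reactants: 11 tert-butyl methyl malonate; 12 2,2,6-trimethyl-4H-1,3-dioxin-4-one
Product: 15 tert-butyl 4-hydroxy-6-methyl-2-oxo-2H-pyran-3-carboxylate, via acetylketene 13 (not isolated), via acetoacetylmalonate 14 (not isolated)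
Conditions: NaH, THF, 0 °C; then 12 added slowly, PhMe, 110 °C (THF distilled off); cold 1 M HCl work-up
Reagents that add atoms: none
Why: Acylketene C-acylation followed by lactonisation, the dioxinone counterpart of the known condensation of malonate enolates with diketene; thermolysis of 12 releases acetylketene, the malonate enolate adds to it at carbon, and the enol oxygen of the new diketone closes the six-membered lactone on the methyl ester, the less hindered of the two, so that the tert-butyl ester stays at C3.

Step 9
Reactants: 15 tert-butyl 4-hydroxy-6-methyl-2-oxo-2H-pyran-3-carboxylate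
Product: 16 tert-butyl 6-methyl-4-[(4-methylbenzenesulfonyl)oxy]-2-oxo-2H-pyran-3-carboxylate
Conditions: TsCl, Et3N, CH2Cl2, 0 °C
Reagents that add atoms: 4-methylbenzenesulfonyl chloride, Cc1ccc(cc1)S(Cl)(=O)=O
Why: O-sulfonylation of the acidic enol (a vinylogous carboxylic acid), which turns C4 into a site for addition–elimination.

Step 10
Reactants: 10 methyl 4-chloro-2-hydroxy-3-methoxy-5-(methoxymethoxy)benzoate; 16 tert-butyl 6-methyl-4-[(4-methylbenzenesulfonyl)oxy]-2-oxo-2H-pyran-3-carboxylate
Product: 17 tert-butyl 4-[3-chloro-2-methoxy-6-(methoxycarbonyl)-4-(methoxymethoxy)phenoxy]-6-methyl-2-oxo-2H-pyran-3-carboxylate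
Conditions: K2CO3, MeCN, rt → 50 °C
Reagents that add atoms: none
Why: Addition–elimination (vinylogous acyl substitution); the phenoxide adds to C4, which is activated by both the lactone carbonyl and the ester, and tosylate leaves from the stabilised enolate, so the ether oxygen is attached before ring B exists.

Step 11
Reactants: 17 tert-butyl 4-[3-chloro-2-methoxy-6-(methoxycarbonyl)-4-(methoxymethoxy)phenoxy]-6-methyl-2-oxo-2H-pyran-3-carboxylate; 18 1,1-dimethoxyethene
Product: 21 tert-butyl 2-[3-chloro-2-methoxy-6-(methoxycarbonyl)-4-(methoxymethoxy)phenoxy]-6-methoxy-4-methylbenzoate, via bicyclic lactone 19 (not isolated), via diene ketal 20 (not isolated)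
Conditions: 18 (6 equiv), PhMe, sealed tube, 120 °C
Reagents that add atoms: none
Why: Inverse-electron-demand Diels–Alder reaction: the HOMO of the ketene acetal meets the LUMO of the pyrone diene (C3=C4–C5=C6), made electron-poor by the C3 ester and the lactone carbonyl, in an asynchronous [4+2] addition in which the CH2 carbon bonds to C6 and the acetal carbon to C3. The bridged lactone 19 then loses CO2 by retro-[4+2] and the diene ketal 20 loses methanol by 1,2-elimination, so ring B closes as a six-membered carbocycle by cycloaddition, with both C–C bonds formed in one step, and becomes aromatic without an oxidant. The closest known reaction type is the addition of 1,1-dimethoxyethene to 3-alkoxycarbonyl-2-pyrones, including ones with a heteroatom donor at C4, which gives 2-methoxybenzoates. No stereocentre is set: the two bridgehead centres of racemic 19 are destroyed on aromatisation. The step needs regioselectivity (methoxy beside the ester carbon, methyl para to it) and chemoselectivity for cycloaddition over displacement of the aryloxy group at C4; the first follows from matched polarisation, C6 being the diene terminus conjugated to both carbonyls and CH2 the nucleophilic end of the acetal, and the second is favoured by neutral, non-polar conditions in which the concerted addition should outrun an ionic Michael addition at C4.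

Step 12
Reactants: 21 tert-butyl 2-[3-chloro-2-methoxy-6-(methoxycarbonyl)-4-(methoxymethoxy)phenoxy]-6-methoxy-4-methylbenzoate
Product: 22 2-[3-chloro-4-hydroxy-2-methoxy-6-(methoxycarbonyl)phenoxy]-6-hydroxy-4-methylbenzoic acid
Conditions: BCl3 (5–6 equiv), CH2Cl2, −78 → 0 °C; then H2O
Reagents that add atoms: none
Why: Lewis acid ether and ester cleavage with chelation control; BCl3 ionises the tert-butyl ester and the MOM acetal and, held in a six-membered chelate by the carboxyl group, removes the methyl ether ortho to it, while the ring A methyl ether, which has no carbonyl neighbour, and the methyl ester should survive at low temperature.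

**Compound list**

1 | 2-chlorobenzene-1,3-diol (2-chlororesorcinol) | Oc1cccc(O)c1Cl | starting material
2 | 3-chloro-2,4-dihydroxybenzaldehyde | O=Cc1ccc(O)c(Cl)c1O | intermediate
3 | 3-chloro-2-hydroxy-4-(methoxymethoxy)benzaldehyde | COCOc1ccc(C=O)c(O)c1Cl | intermediate
4 | 3-chloro-2-methoxy-4-(methoxymethoxy)benzaldehyde | COCOc1ccc(C=O)c(OC)c1Cl | intermediate
5 | 3-chloro-2-methoxy-4-(methoxymethoxy)phenyl formate | COCOc1ccc(OC=O)c(OC)c1Cl | intermediate (not isolated)
6 | 3-chloro-2-methoxy-4-(methoxymethoxy)phenol | COCOc1ccc(O)c(OC)c1Cl | intermediate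
7 | 3-chloro-6-(hydroxymethyl)-2-methoxy-4-(methoxymethoxy)phenol (present as its magnesium salt) | COCOc1cc(CO)c(O)c(OC)c1Cl | intermediate (not isolated)
8 | 4-chloro-2-hydroxy-3-methoxy-5-(methoxymethoxy)benzaldehyde | COCOc1cc(C=O)c(O)c(OC)c1Cl | intermediate
9 | 4-chloro-2-hydroxy-3-methoxy-5-(methoxymethoxy)benzoic acid | COCOc1cc(C(=O)O)c(O)c(OC)c1Cl | intermediate
10 | methyl 4-chloro-2-hydroxy-3-methoxy-5-(methoxymethoxy)benzoate | COC(=O)c1cc(OCOC)c(Cl)c(OC)c1O | intermediate
11 | tert-butyl methyl malonate (1-tert-butyl 3-methyl propanedioate) | COC(=O)CC(=O)OC(C)(C)C | starting material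
12 | 2,2,6-trimethyl-4H-1,3-dioxin-4-one | CC1=CC(=O)OC(C)(C)O1 | starting material
13 | acetylketene (4-oxopent-1-en-1-one skeleton, CH3CO–CH=C=O) | CC(=O)C=C=O | intermediate (not isolated)
14 | 1-tert-butyl 3-methyl 2-(3-oxobutanoyl)propanedioate (present as its sodium enolate) | COC(=O)C(C(=O)CC(C)=O)C(=O)OC(C)(C)C | intermediate (not isolated)
15 | tert-butyl 4-hydroxy-6-methyl-2-oxo-2H-pyran-3-carboxylate | CC1=CC(O)=C(C(=O)OC(C)(C)C)C(=O)O1 | intermediate
16 | tert-butyl 6-methyl-4-[(4-methylbenzenesulfonyl)oxy]-2-oxo-2H-pyran-3-carboxylate | CC1=CC(OS(=O)(=O)c2ccc(C)cc2)=C(C(=O)OC(C)(C)C)C(=O)O1 | intermediate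
17 | tert-butyl 4-[3-chloro-2-methoxy-6-(methoxycarbonyl)-4-(methoxymethoxy)phenoxy]-6-methyl-2-oxo-2H-pyran-3-carboxylate | COC(=O)c1cc(OCOC)c(Cl)c(OC)c1OC1=C(C(=O)OC(C)(C)C)C(=O)OC(C)=C1 | intermediate
18 | 1,1-dimethoxyethene | C=C(OC)OC | starting material
19 | tert-butyl 5-[3-chloro-2-methoxy-6-(methoxycarbonyl)-4-(methoxymethoxy)phenoxy]-8,8-dimethoxy-1-methyl-3-oxo-2-oxabicyclo[2.2.2]oct-5-ene-4-carboxylate (racemic; the two bridgeheads are fixed relative to each other by the bicycle; one enantiomer drawn) | C[C@]12CC(OC)(OC)[C@](C(=O)OC(C)(C)C)(C(=O)O1)C(Oc1c(OC)c(Cl)c(OCOC)cc1C(=O)OC)=C2 | intermediate (not isolated)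
20 | tert-butyl 2-[3-chloro-2-methoxy-6-(methoxycarbonyl)-4-(methoxymethoxy)phenoxy]-6,6-dimethoxy-4-methylcyclohexa-1,3-diene-1-carboxylate | CC1=CC(Oc2c(OC)c(Cl)c(OCOC)cc2C(=O)OC)=C(C(=O)OC(C)(C)C)C(OC)(OC)C1 | intermediate (not isolated)
21 | tert-butyl 2-[3-chloro-2-methoxy-6-(methoxycarbonyl)-4-(methoxymethoxy)phenoxy]-6-methoxy-4-methylbenzoate | COC(=O)c1cc(OCOC)c(Cl)c(OC)c1Oc1cc(C)cc(OC)c1C(=O)OC(C)(C)C | intermediate
22 | 2-[3-chloro-4-hydroxy-2-methoxy-6-(methoxycarbonyl)phenoxy]-6-hydroxy-4-methylbenzoic acid | COC(=O)c1cc(O)c(Cl)c(OC)c1Oc1cc(C)cc(O)c1C(=O)O | target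

**Totals**

Total step count: 12.
Longest linear sequence: 10 steps (steps 1–7, then 10, 11 and 12); the pyrone branch (steps 8 and 9) joins at step 10.

**Steps most likely to fail**

Step 11. The cycloaddition may stall, because the aryloxy donor at C4 and the methyl group at C6 raise the diene LUMO and hinder the first bond. Alternatively the ketene acetal may attack C4 in a Michael sense and expel the ring A phenoxide. The fallback gives up the pyrone and joins an already aromatic ring B by nucleophilic aromatic substitution; it sets out from 10 and comes back to the route at 22. Commercial 1-fluoro-3-methoxy-5-methylbenzene is lithiated between fluorine and methoxy (n-BuLi, THF, −78 °C) and quenched with DMF to give 2-fluoro-6-methoxy-4-methylbenzaldehyde F1. The phenoxide of 10 displaces the fluoride ortho to the formyl group (Cs2CO3, DMF, 90–110 °C) to give methyl 4-chloro-2-(2-formyl-3-methoxy-5-methylphenoxy)-3-methoxy-5-(methoxymethoxy)benzoate F2. Pinnick oxidation (NaClO2, NaH2PO4, 2-methyl-2-butene) gives 2-[3-chloro-2-methoxy-6-(methoxycarbonyl)-4-(methoxymethoxy)phenoxy]-6-methoxy-4-methylbenzoic acid F3. BCl3 under the conditions of step 12 then removes the MOM group and the methyl ether ortho to the carboxyl to give 22.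

Step 10. The hindered, hydrogen-bonded phenoxide may attack the sulfonyl sulfur (tosyl transfer back to the pyronate) or the lactone carbonyl (ring opening) instead of C4. The fallback replaces the sulfonate by a halide, so that the electrophile has no sulfur centre; it sets out from 15 and comes back at 17. Hydroxypyrone 15 is converted with Ph3PCl2 (from Ph3P and C2Cl6) and Et3N in MeCN, the known route from cyclic 1,3-dicarbonyls to β-chloro enones, into tert-butyl 4-chloro-6-methyl-2-oxo-2H-pyran-3-carboxylate F4. F4 is then treated with 10 and K2CO3 in MeCN to give 17 by the same addition–elimination.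

Step 12. The ring A methyl ether, flanked by two ortho substituents, may be lost alongside the intended cleavages. Demethylation of ring B may also stop once the boron carboxylate forms. The fallback separates acidolysis from demethylation; it sets out from 21 and comes back at 22. TFA in wet CH2Cl2 at rt cleaves only the tert-butyl ester and the MOM acetal and gives 2-[3-chloro-4-hydroxy-2-methoxy-6-(methoxycarbonyl)phenoxy]-6-methoxy-4-methylbenzoic acid F5. MgI2 etherate in Et2O/PhMe at 60 °C then removes, through the magnesium carboxylate chelate and iodide attack on the methyl group, only the methyl ether ortho to the carboxyl and gives 22.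

**Further compounds**

F1 | step 11 | 2-fluoro-6-methoxy-4-methylbenzaldehyde | COc1cc(C)cc(F)c1C=O
F2 | step 11 | methyl 4-chloro-2-(2-formyl-3-methoxy-5-methylphenoxy)-3-methoxy-5-(methoxymethoxy)benzoate | COC(=O)c1cc(OCOC)c(Cl)c(OC)c1Oc1cc(C)cc(OC)c1C=O
F3 | step 11 | 2-[3-chloro-2-methoxy-6-(methoxycarbonyl)-4-(methoxymethoxy)phenoxy]-6-methoxy-4-methylbenzoic acid | COC(=O)c1cc(OCOC)c(Cl)c(OC)c1Oc1cc(C)cc(OC)c1C(=O)O
F4 | step 10 | tert-butyl 4-chloro-6-methyl-2-oxo-2H-pyran-3-carboxylate | CC1=CC(Cl)=C(C(=O)OC(C)(C)C)C(=O)O1
F5 | step 12 | 2-[3-chloro-4-hydroxy-2-methoxy-6-(methoxycarbonyl)phenoxy]-6-methoxy-4-methylbenzoic acid | COC(=O)c1cc(O)c(Cl)c(OC)c1Oc1cc(C)cc(OC)c1C(=O)O
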